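**Retrosynthetic overview**
Locants: benzofuranone O1, C2, C3, C3a–C7a (arene = ring A, furanone = ring B); side chain C1' (on C2) to C12'.
Last disconnection: the C2–OH bond. The labile hemiketal stereocentre is made at the very end by a base-free, catalyst-controlled oxygen transfer to the C2–H benzofuranone.
Key disconnection: C7'–C8' (methyl-bearing alkene carbon to ketone carbon), made together with C8'–C9' by carbonylative coupling of a C7' alkenyl iodide, CO and a C9' alkenylstannane.
Enabling feature: C8' is a ketone flanked only by sp2 carbons (C7' of the E-C6'=C7' alkene, C9' of the E-C9'=C10' alkene). The acyl-metal stage therefore has no α- or β-hydrogen, both geometries enter by retention, and the two E alkenes keep C2'=C3' and the C11' hydroxyl away from C8'.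
Ring order: ring A is bought. Ring B, the only ring formed, is closed at O1–C2 from an o-hydroxyaryl ketone (acetophenone dianion + allylic bromide). The chain C1'–C7' comes from syn-carbocupration (C2'=C3') and hydrozirconation–iodination (C6'=C7').

Key step: step 9

Assumption: the C2 hemiketal is taken to hold its configuration in neutral or weakly acidic aprotic media, but to racemise through its alkoxide (ring opening to the o-hydroxyaryl 1,2-diketone). C2 is therefore oxygenated last, without base, and the target is purified on neutral media under inert gas.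

Step 1
Reactants: 1 pent-3-yn-1-ol
Product: 2 5-bromopent-2-yne
Conditions: CBr4, PPh3, CH2Cl2, 0 °C
Reagents that add atoms: carbon tetrabromide, BrC(Br)(Br)Br
Why: Appel reaction, in which the primary alcohol is activated as an alkoxyphosphonium salt and displaced by bromide without touching the internal alkyne.

Step 2
Reactants: 2 5-bromopent-2-yne; 3 ethyl but-2-ynoate
Product: 7 ethyl (E)-3-methyloct-2-en-6-ynoate, via Grignard reagent 4 (not isolated), via alkylcopper 5 (not isolated), via alkenylcopper adduct 6 (not isolated)
Conditions: Mg, THF, rt; CuBr·SMe2, THF–Me2S, −45 °C; 3, −78 °C; aq NH4Cl, −78 °C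
Reagents that add atoms: none
Why: Syn-carbocupration of an alkynoate puts C4' and copper on the same side of the triple bond, and protonation at −78 °C with retention fixes the E-C2'=C3' alkene.

Step 3
Reactants: 7 ethyl (E)-3-methyloct-2-en-6-ynoate
Product: 8 (E)-3-methyloct-2-en-6-yn-1-ol
Conditions: i-Bu2AlH (2.2 equiv), CH2Cl2, −78 °C; aq potassium sodium tartrate
Reagents that add atoms: none
Why: Standard 1,2-reduction of an enoate to the allylic alcohol, which leaves the internal alkyne and the alkene geometry untouched at low temperature.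

Step 4
Reactants: 8 (E)-3-methyloct-2-en-6-yn-1-ol
Product: 10 (2E,6E)-7-iodo-3-methylocta-2,6-dien-1-ol, via bis(zirconocene) species 9 (not isolated)
Conditions: Cp2Zr(H)Cl (3 equiv), THF, rt to 45 °C; I2, THF, −78 to 0 °C
Reagents that add atoms: iodine, [I][I]
Why: Hydrozirconation–iodinolysis, in which syn Zr–H addition is equilibrated by excess hydride so that zirconium sits on the less hindered methyl-bearing C7' and iodinolysis with retention gives the E-alkenyl iodide, while the first equivalent of hydride only masks the hydroxyl as its zirconium alkoxide.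

Step 5
Reactants: 10 (2E,6E)-7-iodo-3-methylocta-2,6-dien-1-ol
Product: 11 (2E,6E)-1-bromo-7-iodo-3-methylocta-2,6-diene
Conditions: CBr4, PPh3, CH2Cl2, −30 to 0 °C; used without chromatography
Reagents that add atoms: carbon tetrabromide, BrC(Br)(Br)Br
Why: Appel bromination under neutral conditions converts the primary allylic alcohol by SN2 without allylic transposition or loss of either alkene geometry.

Step 6
Reactants: 12 1-(2-hydroxy-6-methylphenyl)ethan-1-one; 11 (2E,6E)-1-bromo-7-iodo-3-methylocta-2,6-diene
Product: 14 (4E,8E)-1-(2-hydroxy-6-methylphenyl)-9-iodo-5-methyldeca-4,8-dien-1-one, via dilithium dianion 13 (not isolated)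
Conditions: LiN(i-Pr)2 (2.1 equiv), THF, −78 to −10 °C; 11, −78 to 0 °C; aq NH4Cl
Reagents that add atoms: none
Why: Alkylation of the dianion of an o-hydroxyacetophenone, whose enolate carbon is far more nucleophilic than the chelated phenoxide, so the primary allylic bromide is taken up by SN2 at carbon and forms C2–C1'.

Step 7
Reactants: 14 (4E,8E)-1-(2-hydroxy-6-methylphenyl)-9-iodo-5-methyldeca-4,8-dien-1-one
Product: 17 2-[(2E,6E)-7-iodo-3-methylocta-2,6-dien-1-yl]-4-methylbenzofuran-3(2H)-one (racemic at C2), via dilithium dianion 15 (not isolated), via α-iodoketone phenoxide 16 (not isolated)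
Conditions: LiN(i-Pr)2 (2.1 equiv), THF, −78 °C; cannulated into I2 (1.05 equiv), THF, −78 °C; then rt
Reagents that add atoms: none
Why: Enolate iodination followed by intramolecular Williamson etherification (5-exo-tet), in which inverse addition at −78 °C halogenates only the enolate carbon and on warming the neighbouring phenoxide displaces iodide to close ring B at O1–C2, C2 being left racemic on purpose.

Step 8
Reactants: 18 2-methylbut-3-yn-2-ol
Product: 19 (E)-2-methyl-4-(tributylstannyl)but-3-en-2-ol
Conditions: Bu3SnH, PdCl2(PPh3)2 (2 mol%), THF, 0 °C to rt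
Reagents that add atoms: tributyltin hydride, CCCC[SnH](CCCC)CCCC
Why: Palladium-catalysed syn-hydrostannation of a terminal alkyne, in which the bulky tertiary carbinol directs tin to the terminal carbon and gives the E-alkenylstannane without protection of the hydroxyl.

Step 9
Reactants: 17 2-[(2E,6E)-7-iodo-3-methylocta-2,6-dien-1-yl]-4-methylbenzofuran-3(2H)-one; 19 (E)-2-methyl-4-(tributylstannyl)but-3-en-2-ol; 20 carbon monoxide
Product: 22 2-[(2E,6E,9E)-11-hydroxy-3,7,11-trimethyl-8-oxododeca-2,6,9-trien-1-yl]-4-methylbenzofuran-3(2H)-one (racemic at C2), via acylpalladium iodide 21 (not isolated)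
Conditions: Pd2(dba)3 (2.5 mol%), AsPh3 (20 mol%), CO (3 bar), THF, 50 °C, no base, O2 excluded
Reagents that add atoms: carbon monoxide 20, [C-]#[O+]
Why: Zerovalent palladium inserts into the C7'–I bond of 17 with retention, CO inserts into the alkenyl–palladium bond and thereby makes the C7'–C8' bond (acylpalladium 21), the unhindered stannane 19 transmetalates, and reductive elimination closes C8'–C9', so the whole cross-conjugated hydroxy-dienone is laid down in one unprotected operation. The closest known reaction type is the carbonylative Stille coupling of alkenyl iodides with alkenylstannanes to unsymmetrical divinyl ketones. No ring is closed and no stereocentre is formed, and the E geometries at C6'=C7' and C9'=C10' are carried over with retention from 17 and 19. The step needs carbonylative rather than direct coupling, which is secured by CO pressure and by the α-methyl branch at C7', which slows transmetalation at the alkenylpalladium stage more than it slows CO insertion. It also needs the acylpalladium to ignore internal alkenes and nucleophiles: with E-C6'=C7' any acyl-Heck closure onto C2'=C3' would need a trans-cycloalkene, and E-C9'=C10' keeps the tertiary hydroxyl from lactonising. The base-free medium leaves the acidic C2–H untouched.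

Step 10
Reactants: 22 2-[(2E,6E,9E)-11-hydroxy-3,7,11-trimethyl-8-oxododeca-2,6,9-trien-1-yl]-4-methylbenzofuran-3(2H)-one
Product: 24 (2R)-2-hydroxy-2-[(2E,6E,9E)-11-hydroxy-3,7,11-trimethyl-8-oxododeca-2,6,9-trien-1-yl]-4-methylbenzofuran-3(2H)-one, via aminooxy ketal 23 (not isolated)
Conditions: (S)-3,3'-bis(2,4,6-triisopropylphenyl)-1,1'-binaphthyl-2,2'-diyl hydrogen phosphate [(S)-TRIP, 10 mol%], PhNO (2.5 equiv, in portions), toluene, 0 °C, Ar, dark
Reagents that add atoms: nitrosobenzene, O=Nc1ccccc1
Why: Proposed new method: the phosphoric acid speeds up tautomerisation of 22 to its aromatic 3-hydroxybenzofuran enol and binds the enol O–H at its P=O oxygen and the nitroso nitrogen at its P–OH, so that C2 attacks the nitroso oxygen from one face inside the chiral pocket (this sets C2); a second nitrosobenzene then cleaves the N–O bond of 23 to give the free hemiketal and azoxybenzene without any alkoxide being formed, while isolated alkenes, the dienone and the tertiary alcohol are spectators. The closest known reaction type is the chiral-phosphoric-acid-catalysed α-hydroxylation of α-branched cyclic ketones and β-dicarbonyl compounds with nitrosoarenes (enol catalysis), not yet shown on benzofuran-3(2H)-ones. The (S)-acid is assigned by analogy, the sense of induction has to be checked against the chiroptical data of the natural product, and the (R)-acid is equally available.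

**Compound list**
1 | pent-3-yn-1-ol | CC#CCCO | starting material
2 | 5-bromopent-2-yne | CC#CCCBr | intermediate
3 | ethyl but-2-ynoate | CC#CC(=O)OCC | starting material
4 | pent-3-yn-1-ylmagnesium bromide | CC#CCC[Mg]Br | intermediate
5 | pent-3-yn-1-ylcopper | CC#CCC[Cu] | intermediate
6 | ethyl 2-cuprio-3-methyloct-2-en-6-ynoate (copper cis to the pentynyl chain) | CCOC(=O)/C([Cu])=C(\C)CCC#CC | intermediate
7 | ethyl (E)-3-methyloct-2-en-6-ynoate | CCOC(=O)/C=C(\C)CCC#CC | intermediate
8 | (E)-3-methyloct-2-en-6-yn-1-ol | OC/C=C(\C)CCC#CC | intermediate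
9 | O-zirconated (6E)-7-zirconated dienol, both metals as Cp2ZrCl | Cl[Zr](C1C=CC=C1)(C1C=CC=C1)OC/C=C(\C)CC/C=C(\C)[Zr](Cl)(C1C=CC=C1)C1C=CC=C1 | intermediate
10 | (2E,6E)-7-iodo-3-methylocta-2,6-dien-1-ol | OC/C=C(\C)CC/C=C(\C)I | intermediate
11 | (2E,6E)-1-bromo-7-iodo-3-methylocta-2,6-diene | BrC/C=C(\C)CC/C=C(\C)I | intermediate
12 | 1-(2-hydroxy-6-methylphenyl)ethan-1-one | CC(=O)c1c(C)cccc1O | starting material
13 | dilithium phenoxide-enolate of 12 | C=C(O[Li])c1c(C)cccc1O[Li] | intermediate
14 | (4E,8E)-1-(2-hydroxy-6-methylphenyl)-9-iodo-5-methyldeca-4,8-dien-1-one | C/C(=C\CCC(=O)c1c(C)cccc1O)CC/C=C(\C)I | intermediate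
15 | dilithium phenoxide-(Z)-enolate of 14 | C/C(=C\C/C=C(\O[Li])c1c(C)cccc1O[Li])CC/C=C(\C)I | intermediate
16 | lithium phenoxide of the 2-iodo ketone derived from 14 (racemic) | C/C(=C\CC(I)C(=O)c1c(C)cccc1O[Li])CC/C=C(\C)I | intermediate
17 | 2-[(2E,6E)-7-iodo-3-methylocta-2,6-dien-1-yl]-4-methylbenzofuran-3(2H)-one (racemic) | C/C(=C\CC1Oc2cccc(C)c2C1=O)CC/C=C(\C)I | intermediate
18 | 2-methylbut-3-yn-2-ol | C#CC(C)(C)O | starting material
19 | (E)-2-methyl-4-(tributylstannyl)but-3-en-2-ol | CCCC[Sn](CCCC)(CCCC)/C=C/C(C)(C)O | intermediate
20 | carbon monoxide | [C-]#[O+] | starting material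
21 | C8' acylpalladium iodide derived from 17 and CO (AsPh3 ligands omitted) | C/C(=C\CC1Oc2cccc(C)c2C1=O)CC/C=C(\C)C(=O)[Pd]I | intermediate
22 | 2-[(2E,6E,9E)-11-hydroxy-3,7,11-trimethyl-8-oxododeca-2,6,9-trien-1-yl]-4-methylbenzofuran-3(2H)-one (racemic) | C/C(=C\CC1Oc2cccc(C)c2C1=O)CC/C=C(\C)C(=O)/C=C/C(C)(C)O | intermediate
23 | 2-(N-phenylaminooxy) ketal of 22, same spatial arrangement at C2 as in 24 | C/C(=C\C[C@@]1(ONc3ccccc3)Oc2cccc(C)c2C1=O)CC/C=C(\C)C(=O)/C=C/C(C)(C)O | intermediate
24 | (2R)-2-hydroxy-2-[(2E,6E,9E)-11-hydroxy-3,7,11-trimethyl-8-oxododeca-2,6,9-trien-1-yl]-4-methylbenzofuran-3(2H)-one | C/C(=C\C[C@@]1(O)Oc2cccc(C)c2C1=O)CC/C=C(\C)C(=O)/C=C/C(C)(C)O | target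

**Totals**
Total step count: 10. Longest linear sequence: 9 (steps 1–7, 9, 10).

**Steps most likely to fail**

Step 10 (Proposed new method).
- Risk: weak facial discrimination at the flat enol, attack through nitrogen instead of oxygen, loss of enantiopurity by acid-mediated ring–chain tautomerism, or uncatalysed autoxidation of the enol.
- Fallback with known chemistry (enol silylation, enantioselective manganese-salen oxidation of a silyl enol ether with Rubottom-type silyl shift, buffered desilylation), setting out from 22.
- Et3SiOTf (2.2 equiv) and Et3N in CH2Cl2 at −78 to 0 °C should give the 3-(triethylsilyloxy)benzofuran with silylated tertiary alcohol F1.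
- Oxidation uses trans-N,N'-bis(3,5-di-tert-butylsalicylidene)-1,2-cyclohexanediaminomanganese chloride (as a single enantiomer, chosen for the required face), PhIO and 4-phenylpyridine N-oxide in CH2Cl2. The catalyst enantiomer is first checked on 17.
- This catalyst prefers the aryl-conjugated electron-rich enol ether over the isolated and electron-poor alkenes. It should give the configurationally locked 2-(triethylsilyloxy) ketone F2.
- HF·pyridine buffered with pyridine in THF at 0 °C removes both silyl groups and returns to the route at 24.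

Step 7.
- Risk: proton exchange between the iodoketone and unreacted dianion, leading to over-halogenation, oxidative enolate dimerisation or incomplete conversion.
- The fallback separates halogenation from ring closure and sets out from 14.
- t-BuMe2SiOTf (2.2 equiv) and Et3N should give the aryl silyl ether (Z)-silyl enol ether F3.
- NBS in THF at −78 °C reacts with the enol ether faster than with the trisubstituted alkenes and should give the α-bromo ketone aryl silyl ether F4.
- Bu4NF in THF at 0 °C releases the phenoxide, which closes ring B and returns to the route at 17.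

Step 9.
- Risk: coupling without CO insertion, protodestannylation, or catalyst deactivation under CO.
- The fallback makes the same C7'–C8' bond at the alcohol oxidation level and sets out from 17.
- Cross metathesis of 2-methylbut-3-en-2-ol with crotonaldehyde (second-generation Hoveyda–Grubbs catalyst, CH2Cl2, 40 °C) should give (E)-4-hydroxy-4-methylpent-2-enal F5.
- Nozaki–Hiyama–Kishi coupling of 17 with this aldehyde (CrCl2, NiCl2 1 mol%, DMSO–THF, rt) is selective for the aldehyde over the ring ketone and should give the bis-allylic alcohol F6 as a mixture of diastereomers.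
- MnO2 in CH2Cl2 oxidises only the bis-allylic secondary alcohol and returns to the route at 22.

**Further compounds**
F1 | step 10 | 2-[(2E,6E,9E)-3,7,11-trimethyl-8-oxo-11-(triethylsilyloxy)dodeca-2,6,9-trien-1-yl]-4-methyl-3-(triethylsilyloxy)benzofuran | C/C(=C\Cc1oc2cccc(C)c2c1O[Si](CC)(CC)CC)CC/C=C(\C)C(=O)/C=C/C(C)(C)O[Si](CC)(CC)CC
F2 | step 10 | bis(triethylsilyl) ether of 24, same spatial arrangement at C2 (descriptor S by priority) | C/C(=C\C[C@@]1(O[Si](CC)(CC)CC)Oc2cccc(C)c2C1=O)CC/C=C(\C)C(=O)/C=C/C(C)(C)O[Si](CC)(CC)CC
F3 | step 7 | bis(tert-butyldimethylsilyl) derivative of 14 (aryl silyl ether, Z-silyl enol ether) | C/C(=C\C/C=C(\O[Si](C)(C)C(C)(C)C)c1c(C)cccc1O[Si](C)(C)C(C)(C)C)CC/C=C(\C)I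
F4 | step 7 | (4E,8E)-2-bromo-1-[2-(tert-butyldimethylsilyloxy)-6-methylphenyl]-9-iodo-5-methyldeca-4,8-dien-1-one (racemic) | C/C(=C\CC(Br)C(=O)c1c(C)cccc1O[Si](C)(C)C(C)(C)C)CC/C=C(\C)I
F5 | step 9 | (E)-4-hydroxy-4-methylpent-2-enal | CC(C)(O)/C=C/C=O
F6 | step 9 | 2-[(2E,6E,9E)-8,11-dihydroxy-3,7,11-trimethyldodeca-2,6,9-trien-1-yl]-4-methylbenzofuran-3(2H)-one (diastereomer mixture) | C/C(=C\CC1Oc2cccc(C)c2C1=O)CC/C=C(\C)C(O)/C=C/C(C)(C)O
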